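## Retrosynthetic overview

1. Numbering used here: ring A = C1–C5, C10 (C1 α-OAc, C4 CMe2, C5 α-OH, C10 β-Me); ring B = C5–C10 (C7 β-OAc); ring C = C8, C9, C11, C12, C14 (C14 carries CO2Me); ring D = spiro-lactone C12–C17(=O)–O–C16–C15, with the epoxide on C15–C16.
2. Epoxide ⇐ enol lactone (C15=C16) ⇐ lactol of a γ-aldehydo acid on C12 (C17O2H + C16HO); ring D is made last.
3. Rings B and C ⇐ one radical–polar cascade: C8–C9 (ring B, the B/C fusion bond) by 6-exo attack of a C9 radical on the enoate C8=C14–CO2Me, then C14–C12 (ring C) by 5-exo Michael closure onto C12=C15–C16HO. The enabling feature: C8 is β to the C14 ester and C12 is β to C16 (the acetal carbon, an aldehyde at that stage), while C9 carries only H and is brought in with a carboxyl group that leaves as CO2.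
4. Cascade precursor ⇐ ring A (C1, C10 from yeast desymmetrisation of 2-allyl-2-methylcyclohexane-1,3-dione) with a C5 arm (allylation, ozonolysis, asymmetric alkynylation) and a C10 arm (C9 ester enolate + Baylis–Hillman bromide).
5. Ring order: A (from the dione) → B + C together (step 17) → D (steps 18–20) → epoxide (step 21).

Key step: step 17

Remark: C9 is carried as an epimer mixture from 15 to 22 (it becomes a radical in step 17) and the lactol carbon C16 of 25–27 and 29 is an anomer mixture; both are left undefined in the SMILES. β means the face of the C10 methyl group.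

## Route

Step 1
Reactants: 1 benzyl acrylate; 2 2,2-dimethoxyacetaldehyde
Product: 3 benzyl 3-hydroxy-4,4-dimethoxy-2-methylidenebutanoate (racemic)
Conditions: DABCO (0.5 equiv), dioxane–H2O, rt
Reagents that add atoms: none
Why: Morita–Baylis–Hillman reaction of an acrylate with an activated α,α-dialkoxy aldehyde; the carbinol centre is racemic and disappears in step 2.

Step 2
Reactants: 3 benzyl 3-hydroxy-4,4-dimethoxy-2-methylidenebutanoate
Product: 4 benzyl (2Z)-2-(bromomethyl)-4,4-dimethoxybut-2-enoate
Conditions: NBS, Me2S, CH2Cl2, 0 °C → rt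
Reagents that add atoms: N-bromosuccinimide, O=C1CCC(=O)N1Br
Why: SN2′ bromination of a Baylis–Hillman alcohol through its alkoxysulfonium salt (allylic transposition) should give the Z-2-(bromomethyl)enoate under neutral conditions that leave the acetal intact.

Step 3
Reactants: 5 2-methylcyclohexane-1,3-dione; 6 allyl acetate
Product: 7 2-methyl-2-(prop-2-en-1-yl)cyclohexane-1,3-dione
Conditions: Pd(PPh3)4 (2 mol%), Et3N, THF, 50 °C
Reagents that add atoms: none
Why: Tsuji–Trost C-allylation of a cyclic 1,3-diketone builds the (still achiral) quaternary C10.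

Step 4
Reactants: 7 2-methyl-2-(prop-2-en-1-yl)cyclohexane-1,3-dione
Product: 8 (2S,3S)-3-hydroxy-2-methyl-2-(prop-2-en-1-yl)cyclohexan-1-one
Conditions: baker's yeast, sucrose, H2O, 30 °C
Reagents that add atoms: none
Why: Enzymatic enantiotopic-group-selective ketone reduction (desymmetrisation of a 2,2-disubstituted 1,3-diketone) should set C1 (S) and thereby fix quaternary C10 (S), with OH cis to allyl as the target needs (1α-O, 10β-Me).

Step 5
Reactants: 8 (2S,3S)-3-hydroxy-2-methyl-2-(prop-2-en-1-yl)cyclohexan-1-one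
Product: 9 (2S,3S)-3-[(tert-butyldimethylsilyl)oxy]-2-methyl-2-(prop-2-en-1-yl)cyclohexan-1-one
Conditions: TBSOTf, 2,6-lutidine, CH2Cl2, −78 → 0 °C
Reagents that add atoms: tert-butyldimethylsilyl triflate, CC(C)(C)[Si](C)(C)OS(=O)(=O)C(F)(F)F
Why: Silylation of the hindered secondary alcohol with a silyl triflate protects C1–OH against the base and oxidant of the next steps and blocks retro-aldol cleavage.

Step 6
Reactants: 9 (2S,3S)-3-[(tert-butyldimethylsilyl)oxy]-2-methyl-2-(prop-2-en-1-yl)cyclohexan-1-one
Product: 10 (2S,3S)-3-[(tert-butyldimethylsilyl)oxy]-2,6,6-trimethyl-2-(prop-2-en-1-yl)cyclohexan-1-one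
Conditions: KOtBu (3 equiv), MeI (6 equiv), THF, 0 °C → rt
Reagents that add atoms: iodomethane, CI
Why: Exhaustive enolate methylation installs the C4 gem-dimethyl group, C4 being the only enolisable position of the ketone.

Step 7
Reactants: 10 (2S,3S)-3-[(tert-butyldimethylsilyl)oxy]-2,6,6-trimethyl-2-(prop-2-en-1-yl)cyclohexan-1-one
Product: 11 2-[(1S,6S)-6-[(tert-butyldimethylsilyl)oxy]-1,3,3-trimethyl-2-oxocyclohexyl]acetic acid
Conditions: RuCl3·xH2O (cat.), NaIO4, CCl4–MeCN–H2O, rt
Reagents that add atoms: sodium periodate, [Na+].[O-]I(=O)(=O)=O; water, O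
Why: RuO4-catalysed oxidative cleavage of the terminal alkene gives the acid with one carbon fewer, so the former allyl CH2 becomes C9 and the new carboxyl is the later traceless radical precursor.

Step 8
Reactants: 11 2-[(1S,6S)-6-[(tert-butyldimethylsilyl)oxy]-1,3,3-trimethyl-2-oxocyclohexyl]acetic acid
Product: 12 tert-butyl 2-[(1S,6S)-6-[(tert-butyldimethylsilyl)oxy]-1,3,3-trimethyl-2-oxocyclohexyl]acetate
Conditions: O-tert-butyl-N,N′-diisopropylisourea, CH2Cl2, rt
Reagents that add atoms: O-tert-butyl-N,N′-diisopropylisourea, CC(C)N=C(OC(C)(C)C)NC(C)C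
Why: Neutral tert-butyl transfer from an isourea esterifies the acid without touching the silyl ether and gives an ester that resists organozinc addition.

Step 9
Reactants: 12 tert-butyl 2-[(1S,6S)-6-[(tert-butyldimethylsilyl)oxy]-1,3,3-trimethyl-2-oxocyclohexyl]acetate
Product: 13 ring-A carbinol: tert-butyl ester of the C10 acetic acid arm (C9H2–CO2tBu, α on C10), with 5α-OH, 5β-allyl (C6–C8), 1α-OTBS, 4,4-dimethyl, 10β-methyl
Conditions: allylzinc bromide, THF, 0 °C; H2O quench
Reagents that add atoms: allylzinc bromide, C=CC[Zn]Br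
Why: Barbier-type organozinc allylation of the non-enolisable hindered ketone spares the tert-butyl ester and should occur on the β face, anti to the C10 acetate arm and the C1 silyloxy group, setting C5 with α-OH.

Step 10
Reactants: 13 ring-A carbinol
Product: 14 5α-O-trimethylsilyl ether of 13
Conditions: TMSOTf, 2,6-lutidine, CH2Cl2, 0 °C
Reagents that add atoms: trimethylsilyl triflate, C[Si](C)(C)OS(=O)(=O)C(F)(F)F
Why: Silylation of the tertiary alcohol with a silyl triflate prevents the C5 alkoxide from lactonising onto the C9 ester in step 11 and onto the free acid later.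

Step 11
Reactants: 14 5α-O-trimethylsilyl ether; 4 benzyl (2Z)-2-(bromomethyl)-4,4-dimethoxybut-2-enoate
Product: 15 C9-alkylated diester (C9 epimers): C9 carries CO2tBu and C11H2–C12(CO2Bn)=C15H–C16H(OMe)2; 5β-allyl, 5α-OTMS, 1α-OTBS
Conditions: LiN(iPr)2 (LDA), THF–DMPU, −78 °C; then 4, −78 → −20 °C
Reagents that add atoms: none
Why: Ester enolate alkylation by SN2 at the primary allylic bromide (the β-carbon of 4 is shielded by the acetal) forms C9–C11 and brings in C11, C12, C15, C16 and C17 at once; the C9 configuration is irrelevant.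

Step 12
Reactants: 15 C9-alkylated diester
Product: 16 C7 aldehyde (C5β–CH2–CHO), otherwise as 15
Conditions: O3, CH2Cl2, −78 °C (indicator end-point); PPh3
Reagents that add atoms: ozone, [O-][O+]=O
Why: Ozonolysis is selective because the monosubstituted allyl alkene reacts far faster than the electron-poor, trisubstituted acrylate.

Step 13
Reactants: 16 C7 aldehyde; 17 methyl propiolate
Product: 18 (7S)-propargylic alcohol: C5β–CH2–CH(OH)–C≡C–CO2Me, otherwise as 16
Conditions: Me2Zn, (R,R)-ProPhenol (20 mol%), Ph3PO (cat.), toluene, 0 °C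
Reagents that add atoms: none
Why: Zinc–ProPhenol-catalysed asymmetric alkynylation of the aldehyde forms C7–C8 under ligand control (the ligand enantiomer is chosen to deliver the 7S carbinol) and tolerates the esters and the acetal.

Step 14
Reactants: 18 (7S)-propargylic alcohol
Product: 19 (7S)-γ-hydroxy (E)-enoate: C5β–CH2–CH(OH)–CH=CH–CO2Me (C8=C14), otherwise as 18
Conditions: NaAlH2(OCH2CH2OMe)2 (Red-Al), THF, −78 °C
Reagents that add atoms: none
Why: Alkoxide-directed trans-hydroalumination of the γ-hydroxy ynoate gives the E-enoate at a temperature at which the isolated esters are not attacked.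

Step 15
Reactants: 19 (7S)-γ-hydroxy (E)-enoate
Product: 20 (7S)-acetate of 19
Conditions: Ac2O, DMAP, pyridine, CH2Cl2, rt
Reagents that add atoms: acetic anhydride, CC(=O)OC(C)=O
Why: DMAP-catalysed acylation installs the C7 acetate of the target on the only free hydroxyl.

Step 16
Reactants: 20 (7S)-acetate
Product: 22 cascade precursor: C9 carboxylic acid with C11H2–C12(CO2Bn)=C15H–C16HO, plus the (7S)-acetoxy (E)-enoate arm on C5; 5α-OTMS, 1α-OTBS, via silyl ester pyridinium triflate 21 (not isolated)
Conditions: TMSOTf, 2,6-lutidine, CH2Cl2, 0 °C; then H2O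
Reagents that add atoms: water, O
Why: Silyl triflate/2,6-lutidine unmasking converts the tert-butyl ester into a silyl ester (loss of isobutene) and the dimethyl acetal into an N-(α-methoxyalkyl)lutidinium salt, both hydrolysed on work-up, under non-acidic conditions that keep the silyl ethers, the acetate and the benzyl ester and avoid lactonisation.

Step 17
Reactants: 22 cascade precursor
Product: 23 tricyclic aldehyde: rings A–B–C closed (8β-H, 9α-H), C14 β-CO2Me, C12 carrying β-CH2CHO (C15, C16) and α-CO2Bn (C17); 7β-OAc, 5α-OTMS, 1α-OTBS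
Conditions: Ir[dF(CF3)ppy]2(dtbbpy)PF6 (1 mol%), K2HPO4, DMF (0.01 M), blue LEDs, rt
Reagents that add atoms: none
Why: The excited iridium photocatalyst oxidises the C9 carboxylate, CO2 is lost and the nucleophilic secondary C9 radical adds 6-exo-trig to C8 of the γ-acetoxy enoate (Giese cyclisation: ring B and the C8–C9 bond); the C14 α-ester radical is then reduced by the reduced photocatalyst to the ester enolate, which closes ring C by 5-exo-trig Michael addition to C12, the carbon β to the aldehyde, and the resulting aldehyde enolate is protonated (if C14 closes as a radical onto the same carbon instead, the product is the same). The closest known reaction type is the photoredox decarboxylative conjugate addition of alkyl carboxylic acids, run as a radical–polar crossover annulation. Ring B closes through a chair-like transition state governed by the ring-A stereocentres: C11 on C9 stays equatorial to avoid the axial C10 methyl (9α-H), and the E-enoate and the C7 acetate are equatorial (8β-H), giving the trans B/C fusion on a trans-decalin. In ring C the C14 ester should take the β position, cis to H8 and away from the C7 acetate (this centre is also epimerisable), and a cation-bridged transition state between the enolate oxygen and the enal oxygen should put the CH2CHO arm cis to that ester, so that C15 is β and C17 α at the new quaternary C12. The step needs 6-exo attack at C8 to win over 3-exo attack of the C9 radical on its own formylacrylate and over 1,5-hydrogen transfer, which should hold because the 3-exo adduct reopens faster than it is reduced and the enoate is the only irreversible acceptor in reach; it also needs Michael closure at C12 and not C15, which the stronger activation by the aldehyde and the 5-exo geometry secure.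

Step 18
Reactants: 23 tricyclic aldehyde
Product: 25 lactol (ring D closed as 5-hydroxy-γ-lactone C17(=O)–O–C16H(OH)–C15H2); 7β-OAc, 5α-OTMS, 1α-OTBS, via open aldehydo acid 24 (not isolated)
Conditions: H2 (1 atm), Pd/C, EtOAc, rt
Reagents that add atoms: none
Why: Hydrogenolysis of the benzyl ester frees the C17 acid, which adds to the C16 aldehyde (ring-chain tautomerism of a γ-aldehydo acid) to give the five-membered lactol; no C=C bond is present at this stage.

Step 19
Reactants: 25 lactol
Product: 26 1α,5α-diol lactol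
Conditions: HF·pyridine, THF–pyridine, 0 °C → rt
Reagents that add atoms: none
Why: Fluoride-mediated desilylation removes both silyl ethers, while the acetate, the methyl ester and the lactol tolerate buffered HF.

Step 20
Reactants: 26 1α,5α-diol lactol
Product: 28 enol lactone (C15=C16, 3,3-spiro furan-2(3H)-one) with 1α-OAc, 7β-OAc and free 5α-OH, via anomeric acetate 27 (not isolated)
Conditions: Ac2O, NaOAc, 110 °C
Reagents that add atoms: acetic anhydride, CC(=O)OC(C)=O
Why: Enol lactonisation of a γ-aldehydo acid (pseudo-acid acetate, then loss of acetic acid; C12 has no H, so only C15=C16 can form) runs together with acetylation of the secondary C1 hydroxyl, while the tertiary C5 hydroxyl, flanked by two quaternary carbons, should stay free.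

Step 21
Reactants: 28 enol lactone
Product: 30 spirocaesalmin, via bromohydrin 29 (not isolated)
Conditions: NBS, THF–H2O, 0 °C; then Ag2O, CH2Cl2, rt
Reagents that add atoms: water, O
Why: Bromohydrin formation and SN2 epoxide closure: Br+ should add to C15 from the open face of the enol ether (the one toward C11, the other being screened by the cis C14 ester), water adds anti at C16, and displacement of bromide by the C16 alkoxide then places the epoxide oxygen on the face toward C14, as in the target.

## Compound list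

1 | benzyl acrylate | C=CC(=O)OCc1ccccc1 | starting material
2 | 2,2-dimethoxyacetaldehyde | COC(OC)C=O | starting material
3 | benzyl 3-hydroxy-4,4-dimethoxy-2-methylidenebutanoate (racemic) | C=C(C(O)C(OC)OC)C(=O)OCc1ccccc1 | intermediate
4 | benzyl (2Z)-2-(bromomethyl)-4,4-dimethoxybut-2-enoate | BrC/C(C(=O)OCc1ccccc1)=C\C(OC)OC | intermediate
5 | 2-methylcyclohexane-1,3-dione | CC1C(=O)CCCC1=O | starting material
6 | allyl acetate | C=CCOC(C)=O | starting material
7 | 2-methyl-2-(prop-2-en-1-yl)cyclohexane-1,3-dione | C=CCC1(C)C(=O)CCCC1=O | intermediate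
8 | (2S,3S)-3-hydroxy-2-methyl-2-(prop-2-en-1-yl)cyclohexan-1-one | O=C1CCC[C@H](O)[C@]1(C)CC=C | intermediate
9 | (2S,3S)-3-[(tert-butyldimethylsilyl)oxy]-2-methyl-2-(prop-2-en-1-yl)cyclohexan-1-one | O=C1CCC[C@H](O[Si](C)(C)C(C)(C)C)[C@]1(C)CC=C | intermediate
10 | (2S,3S)-3-[(tert-butyldimethylsilyl)oxy]-2,6,6-trimethyl-2-(prop-2-en-1-yl)cyclohexan-1-one | O=C1C(C)(C)CC[C@H](O[Si](C)(C)C(C)(C)C)[C@]1(C)CC=C | intermediate
11 | 2-[(1S,6S)-6-[(tert-butyldimethylsilyl)oxy]-1,3,3-trimethyl-2-oxocyclohexyl]acetic acid | O=C1C(C)(C)CC[C@H](O[Si](C)(C)C(C)(C)C)[C@]1(C)CC(=O)O | intermediate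
12 | tert-butyl 2-[(1S,6S)-6-[(tert-butyldimethylsilyl)oxy]-1,3,3-trimethyl-2-oxocyclohexyl]acetate | O=C1C(C)(C)CC[C@H](O[Si](C)(C)C(C)(C)C)[C@]1(C)CC(=O)OC(C)(C)C | intermediate
13 | ring-A carbinol (5α-OH, 5β-allyl, 1α-OTBS, C10 arm CH2CO2tBu) | C=CC[C@@]1(O)C(C)(C)CC[C@H](O[Si](C)(C)C(C)(C)C)[C@]1(C)CC(=O)OC(C)(C)C | intermediate
14 | 5α-O-trimethylsilyl ether of 13 | C=CC[C@@]1(O[Si](C)(C)C)C(C)(C)CC[C@H](O[Si](C)(C)C(C)(C)C)[C@]1(C)CC(=O)OC(C)(C)C | intermediate
15 | C9-alkylated diester (C9 epimers) | C=CC[C@@]1(O[Si](C)(C)C)C(C)(C)CC[C@H](O[Si](C)(C)C(C)(C)C)[C@]1(C)C(C(=O)OC(C)(C)C)C/C(C(=O)OCc1ccccc1)=C\C(OC)OC | intermediate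
16 | C7 aldehyde | O=CC[C@@]1(O[Si](C)(C)C)C(C)(C)CC[C@H](O[Si](C)(C)C(C)(C)C)[C@]1(C)C(C(=O)OC(C)(C)C)C/C(C(=O)OCc1ccccc1)=C\C(OC)OC | intermediate
17 | methyl propiolate | C#CC(=O)OC | starting material
18 | (7S)-propargylic alcohol | COC(=O)C#C[C@@H](O)C[C@@]1(O[Si](C)(C)C)C(C)(C)CC[C@H](O[Si](C)(C)C(C)(C)C)[C@]1(C)C(C(=O)OC(C)(C)C)C/C(C(=O)OCc1ccccc1)=C\C(OC)OC | intermediate
19 | (7S)-γ-hydroxy (E)-enoate | COC(=O)/C=C/[C@@H](O)C[C@@]1(O[Si](C)(C)C)C(C)(C)CC[C@H](O[Si](C)(C)C(C)(C)C)[C@]1(C)C(C(=O)OC(C)(C)C)C/C(C(=O)OCc1ccccc1)=C\C(OC)OC | intermediate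
20 | (7S)-acetate | COC(=O)/C=C/[C@@H](OC(C)=O)C[C@@]1(O[Si](C)(C)C)C(C)(C)CC[C@H](O[Si](C)(C)C(C)(C)C)[C@]1(C)C(C(=O)OC(C)(C)C)C/C(C(=O)OCc1ccccc1)=C\C(OC)OC | intermediate
21 | silyl ester pyridinium triflate | COC(=O)/C=C/[C@@H](OC(C)=O)C[C@@]1(O[Si](C)(C)C)C(C)(C)CC[C@H](O[Si](C)(C)C(C)(C)C)[C@]1(C)C(C(=O)O[Si](C)(C)C)C/C(C(=O)OCc1ccccc1)=C\C(OC)[n+]1c(C)cccc1C.[O-]S(=O)(=O)C(F)(F)F | intermediate (not isolated)
22 | cascade precursor (C9 acid, C16 enal) | COC(=O)/C=C/[C@@H](OC(C)=O)C[C@@]1(O[Si](C)(C)C)C(C)(C)CC[C@H](O[Si](C)(C)C(C)(C)C)[C@]1(C)C(C(=O)O)C/C(C(=O)OCc1ccccc1)=C\C=O | intermediate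
23 | tricyclic aldehyde | COC(=O)[C@H]1[C@@H]2[C@@H](OC(C)=O)C[C@@]3(O[Si](C)(C)C)C(C)(C)CC[C@H](O[Si](C)(C)C(C)(C)C)[C@]3(C)[C@H]2C[C@]1(CC=O)C(=O)OCc1ccccc1 | intermediate
24 | open aldehydo acid | COC(=O)[C@H]1[C@@H]2[C@@H](OC(C)=O)C[C@@]3(O[Si](C)(C)C)C(C)(C)CC[C@H](O[Si](C)(C)C(C)(C)C)[C@]3(C)[C@H]2C[C@]1(CC=O)C(=O)O | intermediate (not isolated)
25 | lactol (silyl ethers in place) | COC(=O)[C@H]1[C@@H]2[C@@H](OC(C)=O)C[C@@]3(O[Si](C)(C)C)C(C)(C)CC[C@H](O[Si](C)(C)C(C)(C)C)[C@]3(C)[C@H]2C[C@]12C(=O)OC(O)C2 | intermediate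
26 | 1α,5α-diol lactol | COC(=O)[C@H]1[C@@H]2[C@@H](OC(C)=O)C[C@@]3(O)C(C)(C)CC[C@H](O)[C@]3(C)[C@H]2C[C@]12C(=O)OC(O)C2 | intermediate
27 | anomeric acetate (1α-acetate) | COC(=O)[C@H]1[C@@H]2[C@@H](OC(C)=O)C[C@@]3(O)C(C)(C)CC[C@H](OC(C)=O)[C@]3(C)[C@H]2C[C@]12C(=O)OC(OC(C)=O)C2 | intermediate (not isolated)
28 | enol lactone | COC(=O)[C@H]1[C@@H]2[C@@H](OC(C)=O)C[C@@]3(O)C(C)(C)CC[C@H](OC(C)=O)[C@]3(C)[C@H]2C[C@]12C(=O)OC=C2 | intermediate
29 | bromohydrin | COC(=O)[C@H]1[C@@H]2[C@@H](OC(C)=O)C[C@@]3(O)C(C)(C)CC[C@H](OC(C)=O)[C@]3(C)[C@H]2C[C@]12C(=O)OC(O)[C@H]2Br | intermediate (not isolated)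
30 | spirocaesalmin | COC(=O)[C@H]1[C@@H]2[C@@H](OC(C)=O)C[C@@]3(O)C(C)(C)CC[C@H](OC(C)=O)[C@]3(C)[C@H]2C[C@]12C(=O)O[C@@H]1O[C@@H]12 | target

## Step count and risks

Total step count: 21. Longest linear sequence: 19 steps (steps 3–21, from 5); the side branch (steps 1–2) joins at step 11.

Steps most likely to fail:

Step 17. The C14 enolate may be protonated before it closes ring C, the reversibly formed 3-exo adduct of the C9 radical may be reduced, or facial control at C12 may be poor. The fallback sets out from 22 and runs both closures as an all-radical chain. Esterification with N-hydroxypyridine-2-thione (DCC, cat. DMAP, CH2Cl2, dark) would give the Barton ester F1. Visible-light photolysis with (Me3Si)3SiH in benzene at high dilution would then give the C9 radical, 6-exo closure to C8, 5-exo closure of the C14 radical onto C12 and hydrogen transfer to the α-formyl radical. It returns to the route at 23.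

Step 20. The elimination may stall at the pseudo-acid acetate, or the tertiary C5 alcohol may be acylated or dehydrated at 110 °C. The fallback sets out from 26. Acetylation at room temperature (Ac2O, DMAP, pyridine) would give 27, here isolated. Exchange of the anomeric acetate with PhSeH and BF3·OEt2 would give the phenylseleno lactone F2. Oxidation with H2O2 at 0 °C would give the selenoxide F3, whose syn-elimination delivers the C15=C16 bond. It returns to the route at 28.

Step 21. Bromonium formation may show poor or reversed facial selectivity, which would put the epoxide on the wrong face. The fallback sets out from 28 and uses direct epoxidation with dimethyldioxirane in acetone at 0 °C. This delivers oxygen to the face that the electrophile prefers, so it gives the natural epoxide if that face is the one toward C14. It returns to the route at 30 and makes no new compound (F0).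

Further compounds
F1 | step 17 | Barton ester (O-acyl N-hydroxypyridine-2-thione) of 22 | COC(=O)/C=C/[C@@H](OC(C)=O)C[C@@]1(O[Si](C)(C)C)C(C)(C)CC[C@H](O[Si](C)(C)C(C)(C)C)[C@]1(C)C(C(=O)On1ccccc1=S)C/C(C(=O)OCc1ccccc1)=C\C=O
F2 | step 20 | phenylseleno lactone (C16–SePh) | COC(=O)[C@H]1[C@@H]2[C@@H](OC(C)=O)C[C@@]3(O)C(C)(C)CC[C@H](OC(C)=O)[C@]3(C)[C@H]2C[C@]12C(=O)OC([Se]c1ccccc1)C2
F3 | step 20 | selenoxide of F2 | COC(=O)[C@H]1[C@@H]2[C@@H](OC(C)=O)C[C@@]3(O)C(C)(C)CC[C@H](OC(C)=O)[C@]3(C)[C@H]2C[C@]12C(=O)OC([Se](=O)c1ccccc1)C2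
F0 | step 21 | none | none
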